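**Plan**
- Feature: in the oxolane ring (O1, C2–C5) the ketone carbon sits on C3, next to the O-benzylic carbon C2, and the aryl groups on C2 and C5 share one face. A 2,5-cis 3-aroyloxolane of this kind is what a Prins cyclisation gives when a pinacol shift ends it.
- Cuts: the six phenol esters first, then O1–C5, C4–C5 and C2–C3 together. This leaves 2,4-bis(pivaloyloxy)benzaldehyde and a (1R,2S,3Z)-1,2,5-triarylpent-3-ene-1,2-diol, which is cut at alkyne–carbinol, and the resulting ketone at aryl–carbonyl.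
- Chain assembly: Weinreb amide of (R)-4-hydroxymandelic acid + resorcinol-derived aryl Grignard → α-silyloxy ketone; + 3-arylpropynyl Grignard → propargylic carbinol; silyl ethers exchanged for pivalates; semihydrogenation to the (Z)-alkene.
- Ring: the only ring forms in the key step, first as a six-membered oxanyl cation, then contracted to the oxolane. Ester methanolysis ends the route.
- Stereochemistry: C2 is bought. It directs the carbinol centre through a magnesium chelate and fixes C5 through a chair, the (Z)-alkene fixes C4, and C3 is set by base equilibration while the phenols are still esters.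

Key step: step 10

Assumption: (R)-4-hydroxymandelic acid is purchasable as a single enantiomer; otherwise diazotisation of D-4-hydroxyphenylglycine, which runs with retention, supplies it.
Abbreviations: TBS = tert-butyldimethylsilyl, TES = triethylsilyl, TIPS = triisopropylsilyl, Piv = pivaloyl. Oxolane numbering: O1, C2 (4-hydroxyphenyl), C3 (aroyl), C4 (benzyl), C5 (2,4-dihydroxyphenyl).

**Step 1**
Reactants: 1 (R)-4-hydroxymandelic acid
Product: 2 (2R)-2-hydroxy-2-(4-hydroxyphenyl)-N-methoxy-N-methylacetamide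
Conditions: MeNH(OMe)·HCl, EDC·HCl, HOBt, N-methylmorpholine, DMF, 0 °C → rt
Reagents that add atoms: N,O-dimethylhydroxylamine hydrochloride, CNOC.Cl
Why: Carbodiimide/HOBt amide coupling of an unprotected α-hydroxy acid, in which the amine outcompetes both hydroxyl groups and the benzylic stereocentre is not touched.

**Step 2**
Reactants: 2 (2R)-2-hydroxy-2-(4-hydroxyphenyl)-N-methoxy-N-methylacetamide
Product: 4 (2R)-2-[4-(tert-butyldimethylsilyloxy)phenyl]-N-methoxy-N-methyl-2-(triethylsilyloxy)acetamide, via phenol TBS ether 3 (not isolated)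
Conditions: TBSCl (1.05 equiv), imidazole, DMF, 0 °C; then TESCl (1.3 equiv), 0 °C → rt
Reagents that add atoms: tert-butyldimethylsilyl chloride, CC(C)(C)[Si](C)(C)Cl; triethylsilyl chloride, CC[Si](Cl)(CC)CC
Why: Imidazole-promoted silylation takes the phenol first and the slower secondary alcohol second, so one flask places a robust TBS ether on the phenol and a small TES ether, still able to chelate, on the carbinol oxygen.

**Step 3**
Reactants: 5 4-bromoresorcinol
Product: 6 1-bromo-2,4-bis(triisopropylsilyloxy)benzene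
Conditions: TIPSCl (2.4 equiv), imidazole, DMF, rt → 40 °C
Reagents that add atoms: triisopropylsilyl chloride, CC(C)[Si](Cl)(C(C)C)C(C)C
Why: Standard phenol silylation, with the bulky TIPS group chosen to slow the 1,3 oxygen-to-carbon silyl shift (retro-Brook rearrangement) that threatens an ortho-silyloxy aryl anion in the next step.

**Step 4**
Reactants: 6 1-bromo-2,4-bis(triisopropylsilyloxy)benzene; 4 (2R)-2-[4-(tert-butyldimethylsilyloxy)phenyl]-N-methoxy-N-methyl-2-(triethylsilyloxy)acetamide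
Product: 9 (2R)-1-[2,4-bis(triisopropylsilyloxy)phenyl]-2-[4-(tert-butyldimethylsilyloxy)phenyl]-2-(triethylsilyloxy)ethan-1-one, via aryllithium 7 (not isolated), via arylmagnesium bromide 8 (not isolated)
Conditions: 6 (1.3 equiv), n-BuLi, THF, −78 °C, 15 min; MgBr2·OEt2, −78 → 0 °C; then 4, 0 °C → rt; aq NH4Cl
Reagents that add atoms: none
Why: Bromine–lithium exchange, transmetalation to the less basic Grignard reagent and Weinreb ketone synthesis, in which the chelated tetrahedral adduct prevents over-addition and keeps the α-stereocentre from enolising until the quench.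

**Step 5**
Reactants: 10 (4-bromophenoxy)(tert-butyl)dimethylsilane; 11 methoxyallene
Product: 13 tert-butyldimethyl[4-(prop-2-yn-1-yl)phenoxy]silane, via arylmagnesium bromide 12 (not isolated)
Conditions: Mg, THF, reflux; then 11 (1.2 equiv), CuBr (5 mol %), Et2O/THF, −10 °C → rt; aq NH4Cl
Reagents that add atoms: none
Why: CuBr-catalysed SN2′ substitution of methoxyallene by an aryl Grignard reagent is a known one-step entry to 3-arylprop-1-ynes and avoids a labile 4-silyloxybenzyl halide.

**Step 6**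
Reactants: 13 tert-butyldimethyl[4-(prop-2-yn-1-yl)phenoxy]silane; 9 (2R)-1-[2,4-bis(triisopropylsilyloxy)phenyl]-2-[4-(tert-butyldimethylsilyloxy)phenyl]-2-(triethylsilyloxy)ethan-1-one
Product: 15 (1R,2S)-2-[2,4-bis(triisopropylsilyloxy)phenyl]-1,5-bis[4-(tert-butyldimethylsilyloxy)phenyl]-1-(triethylsilyloxy)pent-3-yn-2-ol, via alkynylmagnesium bromide 14 (not isolated)
Conditions: 13 (2.5 equiv), EtMgBr, THF, 0 °C → rt; added to 9, MgBr2·OEt2 (2 equiv), CH2Cl2, −78 → 0 °C; aq NH4Cl
Reagents that add atoms: none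
Why: In this Cram-chelate addition of an alkynyl Grignard reagent to an α-silyloxy aryl ketone, magnesium bridges the carbonyl and TES-ether oxygens and the slim, weakly basic nucleophile enters past the hydrogen of C1 rather than its aryl group, which should give the (2S) carbinol without enolising C1.

**Step 7**
Reactants: 15 (1R,2S)-2-[2,4-bis(triisopropylsilyloxy)phenyl]-1,5-bis[4-(tert-butyldimethylsilyloxy)phenyl]-1-(triethylsilyloxy)pent-3-yn-2-ol
Product: 17 (1R,2S)-2-[2,4-bis(pivaloyloxy)phenyl]-1,5-bis[4-(pivaloyloxy)phenyl]pent-3-yne-1,2-diol, via hexaol 16 (not isolated)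
Conditions: TBAF (5.5 equiv), THF, 0 °C; then Et3N, PivCl (5 equiv), 0 °C; pH 7 buffer
Reagents that add atoms: pivaloyl chloride, CC(C)(C)C(=O)Cl
Why: Fluoride cleaves all five silyl ethers, and the four ammonium phenoxides are then acylated much faster than the hindered secondary and tertiary alcohols (chemoselective Schotten–Baumann-type O-acylation), so the electron-rich hexaol is never handled.

**Step 8**
Reactants: 17 (1R,2S)-2-[2,4-bis(pivaloyloxy)phenyl]-1,5-bis[4-(pivaloyloxy)phenyl]pent-3-yne-1,2-diol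
Product: 18 (1R,2S,3Z)-2-[2,4-bis(pivaloyloxy)phenyl]-1,5-bis[4-(pivaloyloxy)phenyl]pent-3-ene-1,2-diol
Conditions: H2 (1 atm), Pd/CaCO3 poisoned with Pb(OAc)2, quinoline, EtOAc, rt
Reagents that add atoms: none
Why: Lindlar semihydrogenation delivers both hydrogens syn and so gives the (Z)-alkene, and it follows the ester exchange so that the ionisation-prone allylic carbinol exists only beside deactivated rings.

**Step 9**
Reactants: 19 2,4-dihydroxybenzaldehyde
Product: 20 2,4-bis(pivaloyloxy)benzaldehyde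
Conditions: PivCl (2.5 equiv), Et3N, DMAP (cat.), CH2Cl2, 0 °C → rt
Reagents that add atoms: pivaloyl chloride, CC(C)(C)C(=O)Cl
Why: DMAP-catalysed acylation esterifies both phenols, including the hydrogen-bonded ortho one.

**Step 10**
Reactants: 18 (1R,2S,3Z)-2-[2,4-bis(pivaloyloxy)phenyl]-1,5-bis[4-(pivaloyloxy)phenyl]pent-3-ene-1,2-diol; 20 2,4-bis(pivaloyloxy)benzaldehyde
Product: 23 [(2S,3S,4S,5R)-5-[2,4-bis(pivaloyloxy)phenyl]-4-[4-(pivaloyloxy)benzyl]-2-[4-(pivaloyloxy)phenyl]oxolan-3-yl][2,4-bis(pivaloyloxy)phenyl]methanone, via dioxolane acetal 21 (not isolated), via all-cis C3 epimer 22 (not isolated)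
Conditions: 20 (1.2 equiv), p-TsOH·H2O (5 mol %), MgSO4, CH2Cl2, −20 → 0 °C; then SnCl4 (1.5 equiv), −78 → −30 °C; aq NaHCO3; crude, DBU (0.3 equiv), CH2Cl2, rt
Reagents that add atoms: none
Why: The acid-catalysed condensation gives acetal 21, which SnCl4 opens reversibly; only the (E)-oxocarbenium ion on the oxygen of the diol's C1 (O1–C5 made) can reach the alkene, whose far terminus attacks it (C4–C5), and the bond from the carbinol carbon to the diol's C1 then moves to the electron-deficient carbon (C2–C3), which expels the carbinol carbon from the ring as the aryl ketone. The closest known reaction type is this one itself, the Prins cyclisation–pinacol rearrangement of allylic 1,2-diols and aldehydes to 2,5-cis 3-acyloxolanes. The ring closes 6-endo-trig through a chair to an oxan-4-yl cation and is contracted to the five-membered ring by the 1,2-shift, and a 2-oxonia-Cope/aldol sequence through the same chair would end at the same ketone. C5 is controlled by the bought centre, since the (1R,2S) diol lets the aryl groups on C2, C5 and the carbinol carbon all sit equatorial (2,5-cis); C4 is controlled by the (Z)-alkene, whose benzyl group must stand axial (4,5-cis); C2 migrates with retention; C3 should first arise cis to its neighbours (22) and is then turned by DBU, through the enolate, into the epimer trans to both (23). The step needs the oxocarbenium pathway to outrun ionisation of the tertiary benzylic allylic carbinol and of the benzylic C–O bonds, and needs the arenes to refrain from Friedel–Crafts closure, and the six electron-withdrawing pivalates together with the low temperature secure this. The equilibration is done on the esters because the free 2,4-dihydroxyphenyl ketone would be a phenoxide under base and would enolise far less readily.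

**Step 11**
Reactants: 23 [(2S,3S,4S,5R)-5-[2,4-bis(pivaloyloxy)phenyl]-4-[4-(pivaloyloxy)benzyl]-2-[4-(pivaloyloxy)phenyl]oxolan-3-yl][2,4-bis(pivaloyloxy)phenyl]methanone
Product: 24 [(2S,3S,4S,5R)-5-(2,4-dihydroxyphenyl)-4-(4-hydroxybenzyl)-2-(4-hydroxyphenyl)oxolan-3-yl](2,4-dihydroxyphenyl)methanone
Conditions: K2CO3 (8 equiv), degassed MeOH/THF, argon, 0 °C → rt; aq NH4Cl
Reagents that add atoms: none
Why: Base-mediated transesterification (methanolysis) removes the six aryl esters, the most electrophilic groups present, while C3 already holds its most stable configuration and ring opening by β-elimination would be a disfavoured retro-5-endo-trig process.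

**Compound list**
1 | (R)-4-hydroxymandelic acid | O[C@@H](C(=O)O)c1ccc(O)cc1 | starting material
2 | (2R)-2-hydroxy-2-(4-hydroxyphenyl)-N-methoxy-N-methylacetamide | O[C@@H](C(=O)N(C)OC)c1ccc(O)cc1 | intermediate
3 | (2R)-2-[4-(tert-butyldimethylsilyloxy)phenyl]-2-hydroxy-N-methoxy-N-methylacetamide (not isolated) | O[C@@H](C(=O)N(C)OC)c1ccc(O[Si](C)(C)C(C)(C)C)cc1 | intermediate
4 | (2R)-2-[4-(tert-butyldimethylsilyloxy)phenyl]-N-methoxy-N-methyl-2-(triethylsilyloxy)acetamide | CC[Si](CC)(CC)O[C@@H](C(=O)N(C)OC)c1ccc(O[Si](C)(C)C(C)(C)C)cc1 | intermediate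
5 | 4-bromoresorcinol | Oc1ccc(Br)c(O)c1 | starting material
6 | 1-bromo-2,4-bis(triisopropylsilyloxy)benzene | Brc1ccc(O[Si](C(C)C)(C(C)C)C(C)C)cc1O[Si](C(C)C)(C(C)C)C(C)C | intermediate
7 | 2,4-bis(triisopropylsilyloxy)phenyllithium (not isolated) | [Li]c1ccc(O[Si](C(C)C)(C(C)C)C(C)C)cc1O[Si](C(C)C)(C(C)C)C(C)C | intermediate
8 | 2,4-bis(triisopropylsilyloxy)phenylmagnesium bromide (not isolated) | Br[Mg]c1ccc(O[Si](C(C)C)(C(C)C)C(C)C)cc1O[Si](C(C)C)(C(C)C)C(C)C | intermediate
9 | (2R)-1-[2,4-bis(triisopropylsilyloxy)phenyl]-2-[4-(tert-butyldimethylsilyloxy)phenyl]-2-(triethylsilyloxy)ethan-1-one | CC[Si](CC)(CC)O[C@@H](C(=O)c1ccc(O[Si](C(C)C)(C(C)C)C(C)C)cc1O[Si](C(C)C)(C(C)C)C(C)C)c1ccc(O[Si](C)(C)C(C)(C)C)cc1 | intermediate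
10 | (4-bromophenoxy)(tert-butyl)dimethylsilane | Brc1ccc(O[Si](C)(C)C(C)(C)C)cc1 | starting material
11 | methoxyallene (1-methoxypropa-1,2-diene) | COC=C=C | starting material
12 | 4-(tert-butyldimethylsilyloxy)phenylmagnesium bromide (not isolated) | Br[Mg]c1ccc(O[Si](C)(C)C(C)(C)C)cc1 | intermediate
13 | tert-butyldimethyl[4-(prop-2-yn-1-yl)phenoxy]silane | C#CCc1ccc(O[Si](C)(C)C(C)(C)C)cc1 | intermediate
14 | 3-[4-(tert-butyldimethylsilyloxy)phenyl]prop-1-yn-1-ylmagnesium bromide (not isolated) | Br[Mg]C#CCc1ccc(O[Si](C)(C)C(C)(C)C)cc1 | intermediate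
15 | (1R,2S)-2-[2,4-bis(triisopropylsilyloxy)phenyl]-1,5-bis[4-(tert-butyldimethylsilyloxy)phenyl]-1-(triethylsilyloxy)pent-3-yn-2-ol | CC[Si](CC)(CC)O[C@@H]([C@@](O)(c1ccc(O[Si](C(C)C)(C(C)C)C(C)C)cc1O[Si](C(C)C)(C(C)C)C(C)C)C#CCc1ccc(O[Si](C)(C)C(C)(C)C)cc1)c1ccc(O[Si](C)(C)C(C)(C)C)cc1 | intermediate
16 | (1R,2S)-2-(2,4-dihydroxyphenyl)-1,5-bis(4-hydroxyphenyl)pent-3-yne-1,2-diol (not isolated) | O[C@@H]([C@@](O)(c1ccc(O)cc1O)C#CCc1ccc(O)cc1)c1ccc(O)cc1 | intermediate
17 | (1R,2S)-2-[2,4-bis(pivaloyloxy)phenyl]-1,5-bis[4-(pivaloyloxy)phenyl]pent-3-yne-1,2-diol | O[C@@H]([C@@](O)(c1ccc(OC(=O)C(C)(C)C)cc1OC(=O)C(C)(C)C)C#CCc1ccc(OC(=O)C(C)(C)C)cc1)c1ccc(OC(=O)C(C)(C)C)cc1 | intermediate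
18 | (1R,2S,3Z)-2-[2,4-bis(pivaloyloxy)phenyl]-1,5-bis[4-(pivaloyloxy)phenyl]pent-3-ene-1,2-diol | O[C@@H]([C@@](O)(c1ccc(OC(=O)C(C)(C)C)cc1OC(=O)C(C)(C)C)/C=C\Cc1ccc(OC(=O)C(C)(C)C)cc1)c1ccc(OC(=O)C(C)(C)C)cc1 | intermediate
19 | 2,4-dihydroxybenzaldehyde | O=Cc1ccc(O)cc1O | starting material
20 | 2,4-bis(pivaloyloxy)benzaldehyde | O=Cc1ccc(OC(=O)C(C)(C)C)cc1OC(=O)C(C)(C)C | intermediate
21 | (4S,5R)-2,4-bis[2,4-bis(pivaloyloxy)phenyl]-5-[4-(pivaloyloxy)phenyl]-4-{(1Z)-3-[4-(pivaloyloxy)phenyl]prop-1-en-1-yl}-1,3-dioxolane, both epimers at the acetal carbon (not isolated) | C1(c2ccc(OC(=O)C(C)(C)C)cc2OC(=O)C(C)(C)C)O[C@@H]([C@@](O1)(c2ccc(OC(=O)C(C)(C)C)cc2OC(=O)C(C)(C)C)/C=C\Cc2ccc(OC(=O)C(C)(C)C)cc2)c2ccc(OC(=O)C(C)(C)C)cc2 | intermediate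
22 | (2S,3R,4S,5R) all-cis C3 epimer of 23 (not isolated) | O=C(c1ccc(OC(=O)C(C)(C)C)cc1OC(=O)C(C)(C)C)[C@@H]1[C@H](Cc2ccc(OC(=O)C(C)(C)C)cc2)[C@H](c2ccc(OC(=O)C(C)(C)C)cc2OC(=O)C(C)(C)C)O[C@@H]1c1ccc(OC(=O)C(C)(C)C)cc1 | intermediate
23 | [(2S,3S,4S,5R)-5-[2,4-bis(pivaloyloxy)phenyl]-4-[4-(pivaloyloxy)benzyl]-2-[4-(pivaloyloxy)phenyl]oxolan-3-yl][2,4-bis(pivaloyloxy)phenyl]methanone (hexapivalate of the target) | O=C(c1ccc(OC(=O)C(C)(C)C)cc1OC(=O)C(C)(C)C)[C@H]1[C@H](Cc2ccc(OC(=O)C(C)(C)C)cc2)[C@H](c2ccc(OC(=O)C(C)(C)C)cc2OC(=O)C(C)(C)C)O[C@@H]1c1ccc(OC(=O)C(C)(C)C)cc1 | intermediate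
24 | [(2S,3S,4S,5R)-5-(2,4-dihydroxyphenyl)-4-(4-hydroxybenzyl)-2-(4-hydroxyphenyl)oxolan-3-yl](2,4-dihydroxyphenyl)methanone (CNP0181717.3) | O=C(c1ccc(O)cc1O)[C@H]1[C@H](Cc2ccc(O)cc2)[C@H](c2ccc(O)cc2O)O[C@@H]1c1ccc(O)cc1 | target

**Count**
- Total steps: 11.
- Longest linear sequence: 8 steps (1, 2, 4, 6, 7, 8, 10, 11).

**Steps most likely to fail**

**Step 10.**
- What may go wrong: protic acid, or HCl formed from SnCl4 and the water of condensation, ionises the tertiary benzylic allylic carbinol. That leads to dehydration to a diene or to a classical pinacol shift.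
- The aldehyde component may also be exchanged after a 2-oxonia-Cope event.
- During the DBU stage the enolate may attack the ortho ester.
- Fallback: replace the dehydrative condensation by an anhydrous silyl-transfer route. It sets out from 18, whose two hydroxyl groups are silylated with N-(trimethylsilyl)imidazole in CH2Cl2 to give the bis(trimethylsilyl) ether of the (Z)-diol F1.
- F1 and 20 are then combined with catalytic TMSOTf in CH2Cl2 at −78 °C. The oxocarbenium ion forms from silyl ether and aldehyde with neither water nor protic acid present, and the tertiary silyl ether ends the pinacol shift by losing its silyl group.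
- The same three bonds form. The crude product is 22, where the route is rejoined, and DBU turns it into 23 as before.

**Step 6.**
- What may go wrong: facial selectivity is poor if the silyl ether binds magnesium too weakly. Felkin–Anh attack then gives the 2R epimer, whose aryl group would stand axial and 1,3-diaxial to the benzyl group in the key chair.
- Addition to the hindered ketone may also be slow.
- Fallback: rely on a covalent magnesium alkoxide instead of a dative ether contact. It sets out from 9, whose TES ether is removed with AcOH/THF/H2O (the aryl silyl ethers tolerate this) to give the (R)-α-hydroxy ketone F2, which is kept cold to protect its stereocentre.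
- Three equivalents of 14 first form the magnesium alkoxide, a rigid five-membered chelate (Cram cyclic model), and then add to give the (1R,2S) tetrasilyl alkyne diol F3.
- TBAF converts F3 into 16, where the route is rejoined inside step 7.

**Step 7.**
- What may go wrong: the C1 hydroxyl is acylated as well, the pivaloyl group migrates from the ortho ester to a neighbouring carbinol oxygen under base, or the electron-rich hexaol decomposes.
- Fallback: staged, orthogonal deprotection instead of global desilylation. It sets out from 15, in which Cs2CO3 in DMF/H2O cleaves only the four aryl silyl ethers to give the C1-O-TES tetraphenol F4.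
- Only the unreactive tertiary alcohol is then free, so forcing acylation (PivCl, Et3N, DMAP) is allowed and gives the C1-O-TES tetrapivalate F5.
- AcOH/THF/H2O, harmless now that the rings are deactivated, removes the TES group and the route is rejoined at 17.

**Further compounds**
F1 | step 10 | (1R,2S,3Z)-2-[2,4-bis(pivaloyloxy)phenyl]-1,5-bis[4-(pivaloyloxy)phenyl]-1,2-bis(trimethylsilyloxy)pent-3-ene | C[Si](C)(C)O[C@@H]([C@@](O[Si](C)(C)C)(c1ccc(OC(=O)C(C)(C)C)cc1OC(=O)C(C)(C)C)/C=C\Cc1ccc(OC(=O)C(C)(C)C)cc1)c1ccc(OC(=O)C(C)(C)C)cc1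
F2 | step 6 | (2R)-1-[2,4-bis(triisopropylsilyloxy)phenyl]-2-[4-(tert-butyldimethylsilyloxy)phenyl]-2-hydroxyethan-1-one | O[C@@H](C(=O)c1ccc(O[Si](C(C)C)(C(C)C)C(C)C)cc1O[Si](C(C)C)(C(C)C)C(C)C)c1ccc(O[Si](C)(C)C(C)(C)C)cc1
F3 | step 6 | (1R,2S)-2-[2,4-bis(triisopropylsilyloxy)phenyl]-1,5-bis[4-(tert-butyldimethylsilyloxy)phenyl]pent-3-yne-1,2-diol | O[C@@H]([C@@](O)(c1ccc(O[Si](C(C)C)(C(C)C)C(C)C)cc1O[Si](C(C)C)(C(C)C)C(C)C)C#CCc1ccc(O[Si](C)(C)C(C)(C)C)cc1)c1ccc(O[Si](C)(C)C(C)(C)C)cc1
F4 | step 7 | (1R,2S)-2-(2,4-dihydroxyphenyl)-1,5-bis(4-hydroxyphenyl)-1-(triethylsilyloxy)pent-3-yn-2-ol | CC[Si](CC)(CC)O[C@@H]([C@@](O)(c1ccc(O)cc1O)C#CCc1ccc(O)cc1)c1ccc(O)cc1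
F5 | step 7 | (1R,2S)-2-[2,4-bis(pivaloyloxy)phenyl]-1,5-bis[4-(pivaloyloxy)phenyl]-1-(triethylsilyloxy)pent-3-yn-2-ol | CC[Si](CC)(CC)O[C@@H]([C@@](O)(c1ccc(OC(=O)C(C)(C)C)cc1OC(=O)C(C)(C)C)C#CCc1ccc(OC(=O)C(C)(C)C)cc1)c1ccc(OC(=O)C(C)(C)C)cc1
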